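**Retrosynthetic overview**
- The aldehyde is released last from a Weinreb amide with Cp2Zr(H)Cl; before that, the side-chain ester is made by Steglich coupling of the benzylic (R)-alcohol with (R)-2-methylbutanoic acid (from tiglic acid by asymmetric hydrogenation).
- The benzylic (R)-carbinol comes from the aryl methyl ketone by CBS reduction.
- The dihydrofuran ring (the only ring formed; the benzene ring is bought) and both ring stereocentres come from one organocatalytic operation: chiral-sulfide-catalysed ylide epoxidation of O-silyl 5-acetylsalicylaldehyde with a 2-carbamoylallyl bromide, fluoride-triggered phenoxide opening of the vinyl epoxide (net [4+1]), and acylation in the same flask.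
- The allyl bromide comes from 2-(bromomethyl)acrylic acid and N,O-dimethylhydroxylamine; the aldehyde partner from 5-acetylsalicylaldehyde and TIPSCl.

Assumption: the (2R,5R)-thiolane catalyst is taken to give the (2S,3S)-vinyl epoxide in step 3, by analogy with its (S,S)-selectivity for trans-stilbene oxide; if the first assay shows the opposite sense, the (2S,5S)-catalyst is used with nothing else changed.

**Step 1**
Reactants: 1 2-(bromomethyl)prop-2-enoic acid; 2 N,O-dimethylhydroxylamine hydrochloride
Product: 4 2-(bromomethyl)-N-methoxy-N-methylprop-2-enamide, via 2-(bromomethyl)prop-2-enoyl chloride 3 (not isolated)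
Conditions: (COCl)2, DMF (cat.), CH2Cl2, 0 °C to rt; concentrate; then 2, iPr2NEt, CH2Cl2, −40 to 0 °C
Reagents that add atoms: oxalyl chloride, O=C(Cl)C(=O)Cl (supplies the chlorine of 3 only)
Why: Acid chloride formation followed by N-acylation of the weakly nucleophilic N,O-dimethylhydroxylamine with a hindered base at low temperature (Weinreb amide synthesis) leaves the allylic bromide untouched, and no stereocentre is formed.

**Step 2**
Reactants: 5 5-acetyl-2-hydroxybenzaldehyde; 6 chlorotri(propan-2-yl)silane
Product: 7 5-acetyl-2-{[tri(propan-2-yl)silyl]oxy}benzaldehyde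
Conditions: TIPSCl, imidazole, DMF, rt
Reagents that add atoms: chlorotri(propan-2-yl)silane (6), CC(C)[Si](Cl)(C(C)C)C(C)C
Why: Imidazole-promoted silyl ether formation masks the acidic phenol, which would otherwise protonate the ylide and be O-allylated by 4 in step 3; no stereocentre is formed.

**Step 3**
Reactants: 7 5-acetyl-2-{[tri(propan-2-yl)silyl]oxy}benzaldehyde; 4 2-(bromomethyl)-N-methoxy-N-methylprop-2-enamide; 8 3-methylbutanoic anhydride
Product: 11 (2R,3S)-5-acetyl-2-{3-[methoxy(methyl)amino]-3-oxoprop-1-en-2-yl}-2,3-dihydro-1-benzofuran-3-yl 3-methylbutanoate, via silyloxyaryl vinyl epoxide 9 (not isolated), via dihydrobenzofuran-3-ol alkoxide 10 (not isolated)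
Conditions: (2R,5R)-2,5-dimethylthiolane (20 mol%), Bu4NI (10 mol%), Cs2CO3, 4 Å MS, MeCN, rt, slow addition of 4; then Bu4NF (THF), 0 °C; then (iPrCH2CO)2O, DMAP (cat.), 0 °C to rt
Reagents that add atoms: 3-methylbutanoic anhydride (8), CC(C)CC(=O)OC(=O)CC(C)C
Why: Proposed new method: a chiral-sulfide-catalysed Corey–Chaykovsky epoxidation interrupted by phenoxide ring opening, giving a net asymmetric [4+1] annulation, in which the C2-symmetric thiolane is S-alkylated by 4, Cs2CO3 forms the 2-carbamoylallyl sulfonium ylide, the ylide carbon adds to one face of the aldehyde of 7 and the anti-betaine closes to the trans-(2S,3S)-vinyl epoxide 9 with release of the sulfide (sets C3), fluoride then frees the phenoxide, which opens the epoxide at the allylic carbon by SN2 with inversion to form the five-membered ring (C2 becomes R, trans to the C3 alkoxide 10), and the alkoxide is acylated in the same flask; the closest known chemistry is the chiral-thiolane-catalysed ylide epoxidation of aryl aldehydes with benzyl and simple allyl halides and the base-induced cyclisation of 2-(oxiranyl)phenols to 2,3-dihydrobenzofuran-3-ols, whereas a Morita–Baylis–Hillman-type allyl bromide as ylide precursor, a keto-substituted ortho-silyloxy aryl aldehyde and the one-flask relay to the dihydrobenzofuran are untested.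

**Step 4**
Reactants: 11 (2R,3S)-5-acetyl-2-{3-[methoxy(methyl)amino]-3-oxoprop-1-en-2-yl}-2,3-dihydro-1-benzofuran-3-yl 3-methylbutanoate
Product: 12 (2R,3S)-5-[(1R)-1-hydroxyethyl]-2-{3-[methoxy(methyl)amino]-3-oxoprop-1-en-2-yl}-2,3-dihydro-1-benzofuran-3-yl 3-methylbutanoate
Conditions: (S)-Me-CBS (20 mol%), catecholborane, toluene, −78 to −40 °C; MeOH quench
Reagents that add atoms: none
Why: Corey–Bakshi–Shibata reduction with the (S)-oxazaborolidine gives the (R)-carbinol from an aryl methyl ketone under catalyst control, as with acetophenone, and catecholborane at low temperature spares the ester, the Weinreb amide and the electron-poor 1,1-disubstituted alkene.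

**Step 5**
Reactants: 13 (2E)-2-methylbut-2-enoic acid (tiglic acid)
Product: 14 (2R)-2-methylbutanoic acid
Conditions: H2 (4 atm), Ru(OAc)2[(R)-H8-BINAP] (0.5 mol%), MeOH, 20 °C
Reagents that add atoms: none
Why: Carboxylate-directed asymmetric hydrogenation of an (E)-2-alkyl-2-alkenoic acid with a divalent ruthenium diacetate complex of a BINAP-type ligand sets the α-stereocentre, the (R)-ligand giving the (R)-acid in about 97% ee.

**Step 6**
Reactants: 12 (2R,3S)-5-[(1R)-1-hydroxyethyl]-2-{3-[methoxy(methyl)amino]-3-oxoprop-1-en-2-yl}-2,3-dihydro-1-benzofuran-3-yl 3-methylbutanoate; 14 (2R)-2-methylbutanoic acid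
Product: 15 (2R,3S)-2-{3-[methoxy(methyl)amino]-3-oxoprop-1-en-2-yl}-5-[(1R)-1-{[(2R)-2-methylbutanoyl]oxy}ethyl]-2,3-dihydro-1-benzofuran-3-yl 3-methylbutanoate
Conditions: DCC, DMAP (10 mol%), CH2Cl2, 0 °C to rt
Reagents that add atoms: none
Why: Steglich esterification activates the acid and not the alcohol, so the benzylic C–O bond is kept (retention at the (R)-carbinol), and catalytic DMAP at 0 °C does not epimerise the α-stereocentre of 14.

**Step 7**
Reactants: 15 (2R,3S)-2-{3-[methoxy(methyl)amino]-3-oxoprop-1-en-2-yl}-5-[(1R)-1-{[(2R)-2-methylbutanoyl]oxy}ethyl]-2,3-dihydro-1-benzofuran-3-yl 3-methylbutanoate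
Product: 16 (2R,3S)-5-[(1R)-1-{[(2R)-2-methylbutanoyl]oxy}ethyl]-2-(3-oxoprop-1-en-2-yl)-2,3-dihydro-1-benzofuran-3-yl 3-methylbutanoate
Conditions: Cp2Zr(H)Cl (1.5 equiv), THF, rt, 20 min; SiO2/H2O work-up
Reagents that add atoms: none
Why: Schwartz reagent adds its hydride to the amide carbonyl to give a zirconated N,O-hemiaminal that releases the aldehyde only on work-up (chemoselective amide-to-aldehyde reduction), so the two esters and the alkene are expected to survive and no stereocentre is touched.

**Compound list**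
1 | 2-(bromomethyl)prop-2-enoic acid | C=C(CBr)C(=O)O | starting material
2 | N,O-dimethylhydroxylamine hydrochloride | CNOC.Cl | starting material
3 | 2-(bromomethyl)prop-2-enoyl chloride | C=C(CBr)C(=O)Cl | intermediate
4 | 2-(bromomethyl)-N-methoxy-N-methylprop-2-enamide | C=C(CBr)C(=O)N(C)OC | intermediate
5 | 5-acetyl-2-hydroxybenzaldehyde | CC(=O)c1ccc(O)c(C=O)c1 | starting material
6 | chlorotri(propan-2-yl)silane | CC(C)[Si](Cl)(C(C)C)C(C)C | starting material
7 | 5-acetyl-2-{[tri(propan-2-yl)silyl]oxy}benzaldehyde | CC(=O)c1ccc(O[Si](C(C)C)(C(C)C)C(C)C)c(C=O)c1 | intermediate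
8 | 3-methylbutanoic anhydride | CC(C)CC(=O)OC(=O)CC(C)C | starting material
9 | 2-[(2S,3S)-3-(5-acetyl-2-{[tri(propan-2-yl)silyl]oxy}phenyl)oxiran-2-yl]-N-methoxy-N-methylprop-2-enamide | C=C(C(=O)N(C)OC)[C@@H]1O[C@H]1c1cc(C(C)=O)ccc1O[Si](C(C)C)(C(C)C)C(C)C | intermediate
10 | 2-[(2R,3S)-5-acetyl-3-hydroxy-2,3-dihydro-1-benzofuran-2-yl]-N-methoxy-N-methylprop-2-enamide (present as its tetrabutylammonium alkoxide) | C=C(C(=O)N(C)OC)[C@H]1Oc2ccc(C(C)=O)cc2[C@@H]1O | intermediate
11 | (2R,3S)-5-acetyl-2-{3-[methoxy(methyl)amino]-3-oxoprop-1-en-2-yl}-2,3-dihydro-1-benzofuran-3-yl 3-methylbutanoate | C=C(C(=O)N(C)OC)[C@H]1Oc2ccc(C(C)=O)cc2[C@@H]1OC(=O)CC(C)C | intermediate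
12 | (2R,3S)-5-[(1R)-1-hydroxyethyl]-2-{3-[methoxy(methyl)amino]-3-oxoprop-1-en-2-yl}-2,3-dihydro-1-benzofuran-3-yl 3-methylbutanoate | C=C(C(=O)N(C)OC)[C@H]1Oc2ccc([C@@H](C)O)cc2[C@@H]1OC(=O)CC(C)C | intermediate
13 | (2E)-2-methylbut-2-enoic acid (tiglic acid) | C/C=C(\C)C(=O)O | starting material
14 | (2R)-2-methylbutanoic acid | CC[C@@H](C)C(=O)O | intermediate
15 | (2R,3S)-2-{3-[methoxy(methyl)amino]-3-oxoprop-1-en-2-yl}-5-[(1R)-1-{[(2R)-2-methylbutanoyl]oxy}ethyl]-2,3-dihydro-1-benzofuran-3-yl 3-methylbutanoate | C=C(C(=O)N(C)OC)[C@H]1Oc2ccc([C@@H](C)OC(=O)[C@H](C)CC)cc2[C@@H]1OC(=O)CC(C)C | intermediate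
16 | (2R,3S)-5-[(1R)-1-{[(2R)-2-methylbutanoyl]oxy}ethyl]-2-(3-oxoprop-1-en-2-yl)-2,3-dihydro-1-benzofuran-3-yl 3-methylbutanoate | C=C(C=O)[C@H]1Oc2ccc([C@@H](C)OC(=O)[C@H](C)CC)cc2[C@@H]1OC(=O)CC(C)C | target

**Step count and risks**
Total step count: 7. Longest linear sequence: 5 steps (1 → 4 → 11 → 12 → 15 → 16; the branch from 5 through 7 is equally long).

Most likely to fail, first: step 3, the proposed new step. The sulfide may turn over slowly, the ylide may condense with 4, and the trans/cis ratio and ee of the epoxide are unproven for this ylide. After desilylation the phenoxide could also attack the acrylamide CH2 (seven-membered ring) instead of the allylic epoxide carbon. The fallback uses known reaction types only, sets out from 4 and 7 and comes back at 9, which is then isolated and carried through the fluoride and acylation part of step 3. Bromide 4 and PPh3 (toluene, rt) give {2-[methoxy(methyl)carbamoyl]prop-2-en-1-yl}(triphenyl)phosphonium bromide F1. Wittig olefination of 7 with F1 (K2CO3, MeCN, then catalytic I2 to equilibrate to the E isomer) gives (3E)-4-(5-acetyl-2-{[tri(propan-2-yl)silyl]oxy}phenyl)-N-methoxy-N-methyl-2-methylidenebut-3-enamide F2. Shi epoxidation of the electron-rich styrenyl double bond of F2 gives 9; it uses the L-fructose-derived ketone catalyst (the enantiomer of the usual D-fructose-derived one), Oxone (2KHSO5·KHSO4·K2SO4), K2CO3 buffer, MeCN/dimethoxymethane/H2O, 0 °C. Monoepoxidation of a conjugated diene at its trans-disubstituted double bond is established for this catalyst class, and the stereo-defining step stays organocatalytic.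

Second: step 7. Hydrozirconation or conjugate reduction of the acrylamide, attack on the two benzylic esters, or addition of the liberated N,O-dimethylhydroxylamine to the enal would all cost material carrying the chiral acid. The fallback reorders the end game; it sets out from 12 and comes back at 16. Alcohol 12 is treated with Cp2Zr(H)Cl (2.5 equiv, THF, rt; the free carbinol is held as its zirconium alkoxide) to give (2R,3S)-5-[(1R)-1-hydroxyethyl]-2-(3-oxoprop-1-en-2-yl)-2,3-dihydro-1-benzofuran-3-yl 3-methylbutanoate F3. Here only one ester is present and by-products are removed before the chiral acid is spent. F3 is then esterified with 14 (DCC, DMAP cat., CH2Cl2, 0 °C), which the enal tolerates, to give 16.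

Third: step 1. The amine can displace the very reactive allylic bromide, and the acid chloride can polymerise. The fallback builds the bromide after the amide; it sets out from 2 and comes back at 4. Compound 2 is acylated with acryloyl chloride (K2CO3, CH2Cl2/H2O, 0 °C) to N-methoxy-N-methylprop-2-enamide F4. Morita–Baylis–Hillman hydroxymethylation with paraformaldehyde (DABCO, phenol cat., t-BuOH/H2O, 50 °C) gives 2-(hydroxymethyl)-N-methoxy-N-methylprop-2-enamide F5. Appel bromination of F5 (CBr4, PPh3, CH2Cl2, 0 °C) gives 4.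

**Further compounds**
F1 | step 3 | {2-[methoxy(methyl)carbamoyl]prop-2-en-1-yl}(triphenyl)phosphonium bromide | C=C(C[P+](c1ccccc1)(c1ccccc1)c1ccccc1)C(=O)N(C)OC.[Br-]
F2 | step 3 | (3E)-4-(5-acetyl-2-{[tri(propan-2-yl)silyl]oxy}phenyl)-N-methoxy-N-methyl-2-methylidenebut-3-enamide | C=C(C(=O)N(C)OC)/C=C/c1cc(C(C)=O)ccc1O[Si](C(C)C)(C(C)C)C(C)C
F3 | step 7 | (2R,3S)-5-[(1R)-1-hydroxyethyl]-2-(3-oxoprop-1-en-2-yl)-2,3-dihydro-1-benzofuran-3-yl 3-methylbutanoate | C=C(C=O)[C@H]1Oc2ccc([C@@H](C)O)cc2[C@@H]1OC(=O)CC(C)C
F4 | step 1 | N-methoxy-N-methylprop-2-enamide | C=CC(=O)N(C)OC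
F5 | step 1 | 2-(hydroxymethyl)-N-methoxy-N-methylprop-2-enamide | C=C(CO)C(=O)N(C)OC
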